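## Analysis of the target

Emmaosunin (15) is a flavone, a 4H-chromen-4-one whose benzo ring A and pyranone ring C share C4a and C8a and whose C2 carries a 3-methoxyphenyl ring B. Ring A has no hydrogen left: C5 bears a free hydroxyl, C6, C7 and C8 bear methoxy groups, and ring C carries a further methoxy group on C3 beside the C4 carbonyl. There is no stereocentre and no stereogenic double bond, so every question is one of regiochemistry and of telling six oxygens apart. The sensitive points are the very electron-rich, tetra-oxygenated ring A (easily oxidised towards quinones, and open to ether cleavage by strong Lewis acids) and the pyranone, which opens in hot alkali. The difficulty lies in the hexasubstituted ring A with four oxygens in a row, the oxygen on C3, and the need to finish with exactly one free hydroxyl among five methyl ethers. The plan rests on ring C: the atoms O1, C2, C3, C4, C4a and C8a, with an oxygen on C3, form the one-carbon ring-expanded isomer of a 2-benzylidenebenzofuran-3(2H)-one, whose exocyclic benzylic carbon becomes C2 and whose ring carbon C2 becomes the oxygen-bearing C3. A second feature is used at the end: only O5 can share a six-membered chelate with the C4 carbonyl, which marks its methyl group for selective removal.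

## Retrosynthetic reasoning

**15 to 13.** The last bond to be dealt with is O5–CH3. The target is traced back to its fully methylated ether 13. Carrying six identical ethers keeps ring A inert through all earlier steps and avoids a differentiated C5 oxygen that would have to survive acylation, base and halogen. The forward reaction has to remove one methyl group of six; it can, because a boron Lewis acid bridges O5 and the C4 carbonyl (boron ester 14, not isolated).

**13 to 12.** The O3–CH3 bond is cut next, giving flavonol 12. The C3 hydroxyl is enolic and acidic, so the forward step is a plain O-alkylation, and 12 is exactly what the ring expansion delivers.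

**12 to 10.** In 12 the O1–C2 bond is cut and the C3 hydroxyl is traced to an external oxygen nucleophile. This contracts ring C to the five-membered ring of aurone 10. No other disconnection of ring C brings in the C3 oxygen during ring formation, and this one leads to a precursor made by a simple condensation. The forward reaction must add halogen across the exocyclic alkene (dibromide 11), exchange the ring halide for oxygen, open the furanone, and reclose the liberated phenoxide on the benzylic carbon.

**10 to 8 and 9.** The exocyclic C=C bond is cut into benzofuranone 8 and aldehyde 9. This is the convergent point: ring B enters as a purchased aldehyde, and the forward aldol condensation gives the Z alkene under thermodynamic control.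

**8 to 7.** The O1–C2 bond of the furanone is cut to the ortho-hydroxyaryl chloromethyl ketone 7. The forward step is an intramolecular O-alkylation with a favourable five-membered transition state.

**7 to 4 and 5.** The aryl–acyl bond is cut to phenol 4 and acid chloride 5. Phenol 4 has a single free ring position, and it lies ortho to the hydroxyl, so the acylation has no regiochemical choice. It is run through ester 6 and an acyl shift.

**4 to 1.** The phenolic C–O bond is traced to a C–H bond of arene 1, via aryllithium 2 and boronate 3. The two ring hydrogens of 1 are equivalent, so only one phenol can arise.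

## Alternatives that were turned down

**Alternative 1: aryne plus acylketene.**
- Disconnection: O1–C8a and C4–C4a are cut, so ring C is removed from ring A altogether.
- Forward key step: a fluoride source acts on 2,3,4,5-tetramethoxy-6-(trimethylsilyl)phenyl trifluoromethanesulfonate A2 to give 3,4,5,6-tetramethoxybenzyne A3. Heat cycloreverts 5-methoxy-6-(3-methoxyphenyl)-2,2-dimethyl-4H-1,3-dioxin-4-one A4 to the aroyl(methoxy)ketene A5. A3 and A5 unite in a formal [4+2] addition to give 3,5,6,7,8-pentamethoxy-2-(3-methoxyphenyl)-4H-chromen-4-one A1, which is identical with 13.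
- For it: it is convergent, the aryne is symmetric so there is no regiochemical issue, the C3 methoxy group arrives in place, and nothing depends on how the donor groups of ring A behave in an ionic rearrangement. On convergence and on the saved O-methylation it is stronger than the chosen route.
- Against it: two short-lived partners must meet, and they are released by different triggers (fluoride near room temperature, cycloreversion only on strong heating). A5 dimerises or is intercepted by fluoride. A3 is flanked by two methoxy groups and may add across the C=C bond of the ketene instead of its O=C–C=C unit. A2 needs about three steps from 4 (halogenation, O-silylation with silyl shift, triflation) and A4 about three of its own, and the final demethylation is still required.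
- Comparison: the chosen route is linear but uses only isolable, stable intermediates and cheap reagents, and confines the doubt to one step whose mechanism is well understood.

**Alternative 2: carbonylative three-component annulation.**
- Disconnection: C4a–C4, C4–C3 and O1–C2 are cut, giving 2-iodo-3,4,5,6-tetramethoxyphenol A7, carbon monoxide A9 and 1-ethynyl-3-methoxybenzene A8.
- Forward key step: zerovalent palladium inserts into the C–I bond of A7, A9 inserts, and coupling with A8 gives the alkynone A10. A 6-endo-dig closure by the phenol oxygen then gives 5,6,7,8-tetramethoxy-2-(3-methoxyphenyl)-4H-chromen-4-one A6.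
- For it: one step makes ring C, A7 is one iodination away from 4, and the count is about six operations from 1, equal to or one shorter than the chosen route. On step economy it is at least as good.
- Against it: A6 has no oxygen on C3. A late C–H oxidation of an electron-rich flavone is then needed, followed by methylation and the same demethylation. The C–I bond of A7 is doubly ortho-substituted and very electron-rich, so oxidative addition is slow and direct alkynylation without uptake of A9 competes. A10 can also close 5-exo to aurone 10 instead of A6.
- Comparison: the chosen route installs the C3 oxygen in the ring-forming event itself and needs neither a precious metal nor a toxic gas.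

**Alternative 3: ring A from a squarate.**
- Disconnection: ring A itself is cut (C5–C4a, and earlier C8–C8a). It is built from dimethyl squarate A14 and the preformed pyranone 3-methoxy-2-(3-methoxyphenyl)-4H-pyran-4-one A13, joined as 4-hydroxy-2,3-dimethoxy-4-[5-methoxy-6-(3-methoxyphenyl)-4-oxo-4H-pyran-2-yl]cyclobut-2-en-1-one A12.
- Forward key step: heating A12 opens the four-membered ring to a dienylketene, whose ketene carbon bonds to the pyranone carbon that becomes C4a in a 6π electrocyclisation. Tautomerisation gives the hydroquinone 5,8-dihydroxy-3,6,7-trimethoxy-2-(3-methoxyphenyl)-4H-chromen-4-one A11.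
- For it: the hexasubstituted ring is assembled with all four oxygens placed by construction, and C5 is a free hydroxyl from the start. The end game would be a selective methylation of the unchelated C8 hydroxyl with no demethylation at all; on this point it is stronger than the chosen route.
- Against it: A12 requires A13 metallated at C6 to add to A14. γ-Pyranones are attacked and opened by organolithium reagents, so a halogen or tin handle would be needed on a pyranone that already takes several steps. A11 is a para-hydroquinone and oxidises very readily to the quinone. The step count is clearly higher.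
- Comparison: the chosen route reaches its key step in four classical operations from a purchased arene.

Key step: step 5

Assumption: dibromide 11 is drawn as one enantiomer of the racemic anti adduct; its configuration is erased in the ring expansion and has no bearing on the product.

## Route

Step 1
Reactants: 1 1,2,3,4-tetramethoxybenzene
Product: 4 2,3,4,5-tetramethoxyphenol, via aryllithium 2 (not isolated), via arylboronate 3 (not isolated)
Conditions: n-BuLi, TMEDA, THF, 0 °C; B(OMe)3, −78 °C → rt; then AcOH, 30% H2O2, 0 °C → rt
Reagents that add atoms: hydrogen peroxide, OO (phenol oxygen of 4); n-butyllithium, [Li]CCCC (lithium of 2 only); trimethyl borate, COB(OC)OC (boron and two methoxy groups of 3 only)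
Why: Directed ortho-metalation beside a methoxy group, borylation, and peroxide oxidation of the C–B bond with aryl shift from boron to oxygen; the two ring hydrogens of 1 are equivalent, so a single phenol results, and the weakly acidic oxidation medium spares the electron-rich phenol.

Step 2
Reactants: 4 2,3,4,5-tetramethoxyphenol; 5 chloroacetyl chloride
Product: 7 2-chloro-1-(2-hydroxy-3,4,5,6-tetramethoxyphenyl)ethan-1-one, via aryl chloroacetate 6 (not isolated)
Conditions: ClCH2COCl, BF3·OEt2, 1,2-dichloroethane, 0 °C → 80 °C; aq. NaOAc work-up
Reagents that add atoms: none
Why: O-Acylation followed by a Lewis-acid Fries rearrangement; the acyl group can only move to the one free ring position, which is ortho to the hydroxyl, and BF3·OEt2 is preferred to AlCl3 because it leaves aryl methyl ethers intact.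

Step 3
Reactants: 7 2-chloro-1-(2-hydroxy-3,4,5,6-tetramethoxyphenyl)ethan-1-one
Product: 8 4,5,6,7-tetramethoxybenzofuran-3(2H)-one
Conditions: NaOAc, EtOH, reflux
Reagents that add atoms: none
Why: Intramolecular Williamson etherification, a 5-exo-tet displacement of the α-keto chloride by the phenoxide; acetate is basic enough for this but too weak to cause self-condensation of the benzofuranone.

Step 4
Reactants: 8 4,5,6,7-tetramethoxybenzofuran-3(2H)-one; 9 3-methoxybenzaldehyde
Product: 10 (Z)-4,5,6,7-tetramethoxy-2-(3-methoxybenzylidene)benzofuran-3(2H)-one
Conditions: KOH, MeOH, rt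
Reagents that add atoms: none
Why: Aldol condensation of the Claisen–Schmidt type between the C2 methylene of 8 and a non-enolisable aldehyde, followed by E1cB loss of water; the Z isomer, with the aryl group turned away from the C3 carbonyl, is the thermodynamic product.

Step 5
Reactants: 10 (Z)-4,5,6,7-tetramethoxy-2-(3-methoxybenzylidene)benzofuran-3(2H)-one
Product: 12 3-hydroxy-5,6,7,8-tetramethoxy-2-(3-methoxyphenyl)-4H-chromen-4-one, via aurone dibromide 11 (not isolated)
Conditions: Br2 (1.0 equiv), CH2Cl2, 0 °C, dark; then aq. KOH, THF, 0 °C → rt, argon; acidic work-up
Reagents that add atoms: potassium hydroxide, [K+].[OH-] (oxygen of the C3 hydroxyl of 12); bromine, BrBr (the two bromine atoms of 11 only, lost again as bromide)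
Why: This is the Auwers flavonol synthesis: bromine adds anti across the exocyclic enol-ether double bond of 10 to give the racemic dibromide 11. The ring bromide of 11 sits on a carbon that also bears O1, so it behaves as an α-halo ether and is exchanged for hydroxide to give a hemiketal. The hemiketal collapses, opening the five-membered ring to a phenoxide and an α-bromobenzyl 1,2-diketone. The phenoxide then displaces the benzylic, α-keto bromide in a 6-exo-tet closure that forms O1–C2 and ring C, and the resulting chromane-3,4-dione enolises to the conjugated flavonol, which drives the sequence. No stereocentre is formed in 12, since both centres of 11 become trigonal, so neither the alkene geometry of 10 nor the face of addition matters. The first selectivity needed is addition to the alkene rather than substitution on an arene: ring A has no hydrogen to replace, and ring B, a single anisole ring conjugated to the enone, should be slower than the enol ether towards one equivalent of bromine in the cold. The second is substitution at C2 ahead of loss of bromine back to 10: the methoxy groups para and ortho to O1 raise its donor power and help the C2–Br bond ionise, and aqueous THF is used so that only hydroxide, not an alkoxide, can enter at C2.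

Step 6
Reactants: 12 3-hydroxy-5,6,7,8-tetramethoxy-2-(3-methoxyphenyl)-4H-chromen-4-one
Product: 13 3,5,6,7,8-pentamethoxy-2-(3-methoxyphenyl)-4H-chromen-4-one
Conditions: MeI, K2CO3, acetone, reflux
Reagents that add atoms: iodomethane, CI
Why: Williamson O-methylation of the acidic enolic 3-hydroxyl; it is the only free hydroxyl in 12, so no selectivity question arises.

Step 7
Reactants: 13 3,5,6,7,8-pentamethoxy-2-(3-methoxyphenyl)-4H-chromen-4-one
Product: 15 emmaosunin (5-hydroxy-3,6,7,8-tetramethoxy-2-(3-methoxyphenyl)-4H-chromen-4-one), via dichloroboryl ether 14 (not isolated)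
Conditions: BCl3 (1.1 equiv), CH2Cl2, −78 °C → 0 °C; then H2O
Reagents that add atoms: boron trichloride, ClB(Cl)Cl (boron and two chlorine atoms of 14 only)
Why: Chelation-controlled Lewis-acid ether cleavage: BCl3 bridges the C4 carbonyl oxygen and O5 in a six-membered chelate, chloride takes the O5 methyl group, and water hydrolyses 14 to the phenol; the C3 ether could only form a strained five-membered chelate and the other four none, so one equivalent in the cold should cleave O5 alone.

## Compound list

1 | 1,2,3,4-tetramethoxybenzene | COc1ccc(OC)c(OC)c1OC | starting material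
2 | (2,3,4,5-tetramethoxyphenyl)lithium | [Li]c1cc(OC)c(OC)c(OC)c1OC | intermediate
3 | dimethyl (2,3,4,5-tetramethoxyphenyl)boronate | COB(OC)c1cc(OC)c(OC)c(OC)c1OC | intermediate
4 | 2,3,4,5-tetramethoxyphenol | COc1cc(O)c(OC)c(OC)c1OC | intermediate
5 | chloroacetyl chloride | ClCC(=O)Cl | starting material
6 | 2,3,4,5-tetramethoxyphenyl 2-chloroacetate | COc1cc(OC(=O)CCl)c(OC)c(OC)c1OC | intermediate
7 | 2-chloro-1-(2-hydroxy-3,4,5,6-tetramethoxyphenyl)ethan-1-one | COc1c(OC)c(OC)c(C(=O)CCl)c(O)c1OC | intermediate
8 | 4,5,6,7-tetramethoxybenzofuran-3(2H)-one | COc1c(OC)c(OC)c2c(c1OC)OCC2=O | intermediate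
9 | 3-methoxybenzaldehyde | COc1cccc(C=O)c1 | starting material
10 | (Z)-4,5,6,7-tetramethoxy-2-(3-methoxybenzylidene)benzofuran-3(2H)-one | COc1cccc(/C=C2\Oc3c(OC)c(OC)c(OC)c(OC)c3C2=O)c1 | intermediate
11 | 2-bromo-2-[bromo(3-methoxyphenyl)methyl]-4,5,6,7-tetramethoxybenzofuran-3(2H)-one (racemic anti adduct, 2R,αS enantiomer drawn) | COc1cccc([C@H](Br)[C@@]2(Br)Oc3c(OC)c(OC)c(OC)c(OC)c3C2=O)c1 | intermediate
12 | 3-hydroxy-5,6,7,8-tetramethoxy-2-(3-methoxyphenyl)-4H-chromen-4-one | COc1cccc(-c2oc3c(OC)c(OC)c(OC)c(OC)c3c(=O)c2O)c1 | intermediate
13 | 3,5,6,7,8-pentamethoxy-2-(3-methoxyphenyl)-4H-chromen-4-one | COc1cccc(-c2oc3c(OC)c(OC)c(OC)c(OC)c3c(=O)c2OC)c1 | intermediate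
14 | 5-[(dichloroboranyl)oxy]-3,6,7,8-tetramethoxy-2-(3-methoxyphenyl)-4H-chromen-4-one | COc1cccc(-c2oc3c(OC)c(OC)c(OC)c(OB(Cl)Cl)c3c(=O)c2OC)c1 | intermediate
15 | emmaosunin, 5-hydroxy-3,6,7,8-tetramethoxy-2-(3-methoxyphenyl)-4H-chromen-4-one | COc1cccc(-c2oc3c(OC)c(OC)c(OC)c(O)c3c(=O)c2OC)c1 | target

## Step count and least certain steps

Total: 7 steps. Longest linear sequence: 7 steps (1 to 15); 5 and 9 are purchased.

**Step 5 (key step).** The most likely failure is that the dibromide loses bromine again, or loses hydrogen bromide, faster than hydroxide enters at C2. This ring expansion is known to be sensitive to donor groups ortho and para to the furanone carbonyl, and 10 has methoxy groups at both such positions (C4 and C6). They lower the electrophilicity of C3 and do nothing for ionisation at C2, so the base may instead attack the α-keto bromine and return the aurone. A lesser risk is nuclear bromination of ring B if more than one equivalent of bromine is present. Silver-assisted hydrolysis of the C2 bromide (AgNO3, aqueous acetone) before the base is a first adjustment. The fallback proper abandons the ring expansion and builds ring C by acyl transfer, setting out from phenol 4: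
- Fries acylation as in step 2, but with methoxyacetyl chloride, gives 1-(2-hydroxy-3,4,5,6-tetramethoxyphenyl)-2-methoxyethan-1-one F1.
- O-Aroylation with 3-methoxybenzoyl chloride in pyridine gives 2-(2-methoxyacetyl)-3,4,5,6-tetramethoxyphenyl 3-methoxybenzoate F2.
- Baker–Venkataraman rearrangement (KOH, pyridine, 50 °C) gives 1-(2-hydroxy-3,4,5,6-tetramethoxyphenyl)-2-methoxy-3-(3-methoxyphenyl)propane-1,3-dione F3, with a racemic, enolisable centre.
- Cyclodehydration (H2SO4, AcOH) closes the pyranone and returns to the route at 13, so that only step 7 remains.

**Step 7.** The risk is over-cleavage: the C3 ether also lies next to the carbonyl, and once O5 is bound to boron the neighbouring C6 ether comes within reach, so excess reagent or warming could remove a second methyl group. The fallback replaces the selective dealkylation by a selective alkylation and sets out from flavonol 12, which has no C3 ether to lose. AlCl3 in MeCN cleaves the O5 methyl group to give 3,5-dihydroxy-6,7,8-trimethoxy-2-(3-methoxyphenyl)-4H-chromen-4-one F4. One equivalent of MeI with K2CO3 in acetone at room temperature then methylates the more acidic, less tightly hydrogen-bonded 3-hydroxyl and leaves the chelated 5-hydroxyl, arriving at 15.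

**Step 2.** The acyl shift may be sluggish, because a chloroacetyl cation is a poor migrating electrophile, and prolonged heating with the Lewis acid invites intermolecular acyl transfer or ether cleavage. The fallback installs a plain acetyl group and halogenates afterwards, setting out from 4. AcOH with BF3·OEt2 at 80 °C gives 1-(2-hydroxy-3,4,5,6-tetramethoxyphenyl)ethan-1-one F5. CuBr2 in refluxing EtOAc/CHCl3 brominates the methyl ketone to 2-bromo-1-(2-hydroxy-3,4,5,6-tetramethoxyphenyl)ethan-1-one F6; the ring has no free position. NaOAc in refluxing EtOH closes it to 8, where the route is rejoined.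

**Step 1.** Metalation may be incomplete, or the very electron-rich phenol may be oxidised further by the peroxide towards a quinone. The fallback introduces the oxygen by way of a formyl group, setting out from 1. Vilsmeier formylation (POCl3, DMF, 80 °C, aqueous work-up) gives 2,3,4,5-tetramethoxybenzaldehyde F7. Baeyer–Villiger oxidation with mCPBA in CH2Cl2 gives 2,3,4,5-tetramethoxyphenyl formate F8, and hydrolysis with aqueous NaOH followed by acidification gives 4.

## Further compounds

F1 | step 5 | 1-(2-hydroxy-3,4,5,6-tetramethoxyphenyl)-2-methoxyethan-1-one | COCC(=O)c1c(O)c(OC)c(OC)c(OC)c1OC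
F2 | step 5 | 2-(2-methoxyacetyl)-3,4,5,6-tetramethoxyphenyl 3-methoxybenzoate | COCC(=O)c1c(OC(=O)c2cccc(OC)c2)c(OC)c(OC)c(OC)c1OC
F3 | step 5 | 1-(2-hydroxy-3,4,5,6-tetramethoxyphenyl)-2-methoxy-3-(3-methoxyphenyl)propane-1,3-dione (racemic) | COc1cccc(C(=O)C(OC)C(=O)c2c(O)c(OC)c(OC)c(OC)c2OC)c1
F4 | step 7 | 3,5-dihydroxy-6,7,8-trimethoxy-2-(3-methoxyphenyl)-4H-chromen-4-one | COc1cccc(-c2oc3c(OC)c(OC)c(OC)c(O)c3c(=O)c2O)c1
F5 | step 2 | 1-(2-hydroxy-3,4,5,6-tetramethoxyphenyl)ethan-1-one | CC(=O)c1c(O)c(OC)c(OC)c(OC)c1OC
F6 | step 2 | 2-bromo-1-(2-hydroxy-3,4,5,6-tetramethoxyphenyl)ethan-1-one | BrCC(=O)c1c(O)c(OC)c(OC)c(OC)c1OC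
F7 | step 1 | 2,3,4,5-tetramethoxybenzaldehyde | COc1cc(C=O)c(OC)c(OC)c1OC
F8 | step 1 | 2,3,4,5-tetramethoxyphenyl formate | COc1cc(OC=O)c(OC)c(OC)c1OC
A1 | alternative 1 | 3,5,6,7,8-pentamethoxy-2-(3-methoxyphenyl)-4H-chromen-4-one | COc1cccc(-c2oc3c(OC)c(OC)c(OC)c(OC)c3c(=O)c2OC)c1
A2 | alternative 1 | 2,3,4,5-tetramethoxy-6-(trimethylsilyl)phenyl trifluoromethanesulfonate | COc1c(OC)c(OC)c([Si](C)(C)C)c(OS(=O)(=O)C(F)(F)F)c1OC
A3 | alternative 1 | 3,4,5,6-tetramethoxybenzyne | COC1=C(OC)C(OC)=C(OC)C#C1
A4 | alternative 1 | 5-methoxy-6-(3-methoxyphenyl)-2,2-dimethyl-4H-1,3-dioxin-4-one | COC1=C(c2cccc(OC)c2)OC(C)(C)OC1=O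
A5 | alternative 1 | 2-methoxy-3-(3-methoxyphenyl)-3-oxoprop-1-en-1-one | COC(=C=O)C(=O)c1cccc(OC)c1
A6 | alternative 2 | 5,6,7,8-tetramethoxy-2-(3-methoxyphenyl)-4H-chromen-4-one | COc1cccc(-c2cc(=O)c3c(OC)c(OC)c(OC)c(OC)c3o2)c1
A7 | alternative 2 | 2-iodo-3,4,5,6-tetramethoxyphenol | COc1c(OC)c(OC)c(I)c(O)c1OC
A8 | alternative 2 | 1-ethynyl-3-methoxybenzene | COc1cccc(C#C)c1
A9 | alternative 2 | carbon monoxide | [C-]#[O+]
A10 | alternative 2 | 1-(2-hydroxy-3,4,5,6-tetramethoxyphenyl)-3-(3-methoxyphenyl)prop-2-yn-1-one | COc1cccc(C#CC(=O)c2c(O)c(OC)c(OC)c(OC)c2OC)c1
A11 | alternative 3 | 5,8-dihydroxy-3,6,7-trimethoxy-2-(3-methoxyphenyl)-4H-chromen-4-one | COc1cccc(-c2oc3c(O)c(OC)c(OC)c(O)c3c(=O)c2OC)c1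
A12 | alternative 3 | 4-hydroxy-2,3-dimethoxy-4-[5-methoxy-6-(3-methoxyphenyl)-4-oxo-4H-pyran-2-yl]cyclobut-2-en-1-one | COC1=C(OC)C(O)(c2cc(=O)c(OC)c(-c3cccc(OC)c3)o2)C1=O
A13 | alternative 3 | 3-methoxy-2-(3-methoxyphenyl)-4H-pyran-4-one | COc1cccc(-c2occc(=O)c2OC)c1
A14 | alternative 3 | dimethyl squarate (3,4-dimethoxycyclobut-3-ene-1,2-dione) | COC1=C(OC)C(=O)C1=O
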